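**Retrosynthetic overview**
1. Naamidine F ⇒ its 2,3,4,5-tetramethoxybenzyl precursor; the quinone is unmasked last by oxidative demethylation.
2. Dehydrohydantoin unit ⇒ 2-aminoimidazole + O-silylated 1-methylparabanic acid (ring made beforehand from N-methylurea and oxalyl chloride).
3. 2-Aminoimidazole ring ⇒ α-(methylamino) ketone + cyanamide.
4. α-Amino ketone ⇒ crossed Claisen condensation (key C–C bond) of a Boc-N-methyl amino acid imidazolide with the lithium enolate of tert-butyl (4-methoxyphenyl)acetate, then acidolysis and decarboxylation.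
5. Amino acid ⇒ Boc-sarcosinate enolate + 2,3,4,5-tetramethoxybenzyl bromide (from 2,3,4-trimethoxybenzaldehyde). Ring order: parabanic ring (side branch), imidazole, quinone.

Assumption: the target has no stereocentre, so there is no enantiomer to select; the stereocentres of the intermediates are racemic and vanish when the imidazole forms.

**Step 1**
Reactants: 1 2,3,4-trimethoxybenzaldehyde
Product: 3 2,3,4-trimethoxyphenol, via aryl formate 2 (not isolated)
Conditions: 30% H2O2, cat. H2SO4, MeOH, rt, 16 h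
Reagents that add atoms: hydrogen peroxide, OO
Why: Dakin oxidation, in which the electron-rich aryl group migrates to oxygen in the peroxide adduct and the resulting formate is methanolysed in situ.

**Step 2**
Reactants: 3 2,3,4-trimethoxyphenol
Product: 4 1,2,3,4-tetramethoxybenzene
Conditions: MeI, K2CO3, acetone, reflux
Reagents that add atoms: iodomethane, CI
Why: Williamson ether synthesis of a phenoxide with an unhindered methyl electrophile.

**Step 3**
Reactants: 4 1,2,3,4-tetramethoxybenzene
Product: 6 2,3,4,5-tetramethoxybenzaldehyde, via iminium salt 5 (not isolated)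
Conditions: POCl3, DMF, 0 → 80 °C; then ice, aq NaOAc
Reagents that add atoms: N,N-dimethylformamide, CN(C)C=O; water, O
Why: Vilsmeier–Haack formylation at one of the two equivalent free positions (ortho and para to methoxy groups), followed by hydrolysis of the iminium salt.

**Step 4**
Reactants: 6 2,3,4,5-tetramethoxybenzaldehyde
Product: 7 (2,3,4,5-tetramethoxyphenyl)methanol
Conditions: NaBH4, MeOH, 0 °C
Reagents that add atoms: none
Why: Borohydride reduction of an aldehyde, with nothing else reducible present.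

**Step 5**
Reactants: 7 (2,3,4,5-tetramethoxyphenyl)methanol
Product: 8 1-(bromomethyl)-2,3,4,5-tetramethoxybenzene
Conditions: PBr3 (0.4 equiv), CH2Cl2, 0 °C, 1 h; used at once
Reagents that add atoms: phosphorus tribromide, BrP(Br)Br
Why: Bromide displacement on the benzylic phosphite ester (Appel-type alcohol-to-bromide conversion with PBr3) under conditions that leave aryl methyl ethers untouched.

**Step 6**
Reactants: 8 1-(bromomethyl)-2,3,4,5-tetramethoxybenzene; 9 methyl N-(tert-butoxycarbonyl)-N-methylglycinate (Boc-Sar-OMe)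
Product: 11 methyl 2-[(tert-butoxycarbonyl)(methyl)amino]-3-(2,3,4,5-tetramethoxyphenyl)propanoate (racemic), via lithium enolate 10 (not isolated)
Conditions: 9 (1.3 equiv), LiHMDS (1.3 equiv), THF, −78 °C, 45 min; then 8, −78 → 0 °C
Reagents that add atoms: none
Why: SN2 enolate alkylation of a carbamate-protected glycine ester with a reactive benzylic bromide; the new stereocentre forms as the racemate, which is harmless because it becomes an sp2 imidazole carbon in step 11.

**Step 7**
Reactants: 11 methyl 2-[(tert-butoxycarbonyl)(methyl)amino]-3-(2,3,4,5-tetramethoxyphenyl)propanoate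
Product: 12 2-[(tert-butoxycarbonyl)(methyl)amino]-3-(2,3,4,5-tetramethoxyphenyl)propanoic acid (racemic)
Conditions: LiOH·H2O, THF/MeOH/H2O, rt; then cold 1 M HCl to pH 3
Reagents that add atoms: lithium hydroxide, [Li+].[OH-]
Why: Saponification of a methyl ester, to which the Boc carbamate and the aryl ethers are inert.

**Step 8**
Reactants: 13 (4-methoxyphenyl)acetic acid
Product: 14 tert-butyl (4-methoxyphenyl)acetate
Conditions: Cl3CC(=NH)OtBu (2 equiv), CH2Cl2/cyclohexane, rt, 16 h
Reagents that add atoms: tert-butyl 2,2,2-trichloroacetimidate, CC(C)(C)OC(=N)C(Cl)(Cl)Cl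
Why: Trichloroacetimidate esterification, in which the acid protonates the imidate and is tert-butylated without any strong acid or base.

**Step 9**
Reactants: 12 2-[(tert-butoxycarbonyl)(methyl)amino]-3-(2,3,4,5-tetramethoxyphenyl)propanoic acid; 14 tert-butyl (4-methoxyphenyl)acetate
Product: 17 tert-butyl 4-[(tert-butoxycarbonyl)(methyl)amino]-2-(4-methoxyphenyl)-3-oxo-5-(2,3,4,5-tetramethoxyphenyl)pentanoate (racemic diastereomer mixture), via acyl imidazolide 15 (not isolated), via lithium enolate 16 (not isolated)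
Conditions: 12, CDI (1.1 equiv), THF, rt, 1 h; cannulate into 14 (3.2 equiv) + LiHMDS (3.2 equiv), THF, −78 → −20 °C; aq NH4Cl
Reagents that add atoms: none
Why: Crossed Claisen condensation in which the pre-formed ester enolate 16 is C-acylated by the activated acyl imidazolide 15 and the β-keto ester is at once deprotonated to its stabilised enolate, which stops a second addition; both new stereocentres (diastereomer mixture) are erased in steps 10 and 11.

**Step 10**
Reactants: 17 tert-butyl 4-[(tert-butoxycarbonyl)(methyl)amino]-2-(4-methoxyphenyl)-3-oxo-5-(2,3,4,5-tetramethoxyphenyl)pentanoate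
Product: 19 1-(4-methoxyphenyl)-3-(methylamino)-4-(2,3,4,5-tetramethoxyphenyl)butan-2-one trifluoroacetate (racemic), via β-keto acid salt 18 (not isolated)
Conditions: TFA/CH2Cl2 (1:2), 0 °C → rt, 3 h; concentrate; toluene, 50 °C, 30 min
Reagents that add atoms: trifluoroacetic acid, OC(=O)C(F)(F)F
Why: Acidolysis removes the Boc group and the tert-butyl ester together and the α-aryl β-keto acid decarboxylates readily, while the ammonium salt form keeps the α-amino ketone from self-condensing.

**Step 11**
Reactants: 19 1-(4-methoxyphenyl)-3-(methylamino)-4-(2,3,4,5-tetramethoxyphenyl)butan-2-one trifluoroacetate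
Product: 21 4-(4-methoxybenzyl)-1-methyl-5-(2,3,4,5-tetramethoxybenzyl)-1H-imidazol-2-amine, via guanidine 20 (not isolated)
Conditions: H2NCN (5 equiv), EtOH/H2O (1:1), pH 4.5, 95 °C, 3 h; then aq Na2CO3
Reagents that add atoms: cyanamide, NC#N
Why: Cyanamide cyclocondensation (Marckwald-type 2-aminoimidazole synthesis), in which the secondary amine adds to the nitrile and the guanidine NH2 then condenses with the ketone with loss of water, so N-methyl ends up unambiguously next to the tetramethoxybenzyl carbon.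

**Step 12**
Reactants: 22 N-methylurea
Product: 23 1-methylimidazolidine-2,4,5-trione (1-methylparabanic acid)
Conditions: (COCl)2, THF, 0 °C → reflux
Reagents that add atoms: oxalyl chloride, O=C(Cl)C(=O)Cl
Why: Double N-acylation of the urea by the 1,2-bis-electrophile closes the five-membered trione ring with loss of HCl.

**Step 13**
Reactants: 21 4-(4-methoxybenzyl)-1-methyl-5-(2,3,4,5-tetramethoxybenzyl)-1H-imidazol-2-amine; 23 1-methylimidazolidine-2,4,5-trione
Product: 25 4-{[4-(4-methoxybenzyl)-1-methyl-5-(2,3,4,5-tetramethoxybenzyl)-1H-imidazol-2-yl]amino}-1-methyl-1H-imidazole-2,5-dione, via silyl imidate 24 (not isolated)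
Conditions: 23 (1.5 equiv), BSA (2 equiv), MeCN, reflux, 1 h; evaporate; then 21, toluene, reflux, 14 h; MeOH quench
Reagents that add atoms: none
Why: Addition–elimination of the exocyclic NH2 at the O-silylated C4 of the parabanic ring (silyl-imidate activation, loss of Me3SiOH) gives the conjugated amidine, the condensation known for other naamidines.

**Step 14**
Reactants: 25 4-{[4-(4-methoxybenzyl)-1-methyl-5-(2,3,4,5-tetramethoxybenzyl)-1H-imidazol-2-yl]amino}-1-methyl-1H-imidazole-2,5-dione
Product: 26 naamidine F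
Conditions: CAN (2.5 equiv), MeCN/H2O (2:1), 0 °C, 15 min
Reagents that add atoms: water, O
Why: CAN oxidative demethylation, in which the tetramethoxyarene (the most electron-rich π-system, the heterocycle being protonated in the acidic medium) is oxidised, water adds at the para-related C2 and C5 methoxy carbons and two MeOH are lost to give the 2,3-dimethoxy-1,4-benzoquinone.

**Compound list**
1 | 2,3,4-trimethoxybenzaldehyde | O=Cc1ccc(OC)c(OC)c1OC | starting material
2 | 2,3,4-trimethoxyphenyl formate (not isolated) | O=COc1ccc(OC)c(OC)c1OC | intermediate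
3 | 2,3,4-trimethoxyphenol | Oc1ccc(OC)c(OC)c1OC | intermediate
4 | 1,2,3,4-tetramethoxybenzene | COc1ccc(OC)c(OC)c1OC | intermediate
5 | N,N-dimethyl-(2,3,4,5-tetramethoxybenzylidene)iminium chloride (not isolated) | C[N+](C)=Cc1cc(OC)c(OC)c(OC)c1OC.[Cl-] | intermediate
6 | 2,3,4,5-tetramethoxybenzaldehyde | O=Cc1cc(OC)c(OC)c(OC)c1OC | intermediate
7 | (2,3,4,5-tetramethoxyphenyl)methanol | OCc1cc(OC)c(OC)c(OC)c1OC | intermediate
8 | 1-(bromomethyl)-2,3,4,5-tetramethoxybenzene | BrCc1cc(OC)c(OC)c(OC)c1OC | intermediate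
9 | methyl N-(tert-butoxycarbonyl)-N-methylglycinate (Boc-Sar-OMe) | COC(=O)CN(C)C(=O)OC(C)(C)C | starting material
10 | lithium enolate of 9 (not isolated) | COC([O-])=CN(C)C(=O)OC(C)(C)C.[Li+] | intermediate
11 | methyl 2-[(tert-butoxycarbonyl)(methyl)amino]-3-(2,3,4,5-tetramethoxyphenyl)propanoate (racemic) | COC(=O)C(Cc1cc(OC)c(OC)c(OC)c1OC)N(C)C(=O)OC(C)(C)C | intermediate
12 | 2-[(tert-butoxycarbonyl)(methyl)amino]-3-(2,3,4,5-tetramethoxyphenyl)propanoic acid (racemic) | OC(=O)C(Cc1cc(OC)c(OC)c(OC)c1OC)N(C)C(=O)OC(C)(C)C | intermediate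
13 | (4-methoxyphenyl)acetic acid | COc1ccc(CC(=O)O)cc1 | starting material
14 | tert-butyl (4-methoxyphenyl)acetate | COc1ccc(CC(=O)OC(C)(C)C)cc1 | intermediate
15 | tert-butyl [1-(1H-imidazol-1-yl)-1-oxo-3-(2,3,4,5-tetramethoxyphenyl)propan-2-yl](methyl)carbamate (acyl imidazolide of 12; racemic; not isolated) | CC(C)(C)OC(=O)N(C)C(Cc1cc(OC)c(OC)c(OC)c1OC)C(=O)n1ccnc1 | intermediate
16 | lithium enolate of 14 (not isolated) | COc1ccc(C=C([O-])OC(C)(C)C)cc1.[Li+] | intermediate
17 | tert-butyl 4-[(tert-butoxycarbonyl)(methyl)amino]-2-(4-methoxyphenyl)-3-oxo-5-(2,3,4,5-tetramethoxyphenyl)pentanoate (racemic diastereomer mixture) | COc1ccc(cc1)C(C(=O)OC(C)(C)C)C(=O)C(Cc1cc(OC)c(OC)c(OC)c1OC)N(C)C(=O)OC(C)(C)C | intermediate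
18 | 2-(4-methoxyphenyl)-4-(methylamino)-3-oxo-5-(2,3,4,5-tetramethoxyphenyl)pentanoic acid trifluoroacetate (not isolated) | CNC(Cc1cc(OC)c(OC)c(OC)c1OC)C(=O)C(C(O)=O)c1ccc(OC)cc1.OC(=O)C(F)(F)F | intermediate
19 | 1-(4-methoxyphenyl)-3-(methylamino)-4-(2,3,4,5-tetramethoxyphenyl)butan-2-one trifluoroacetate (racemic) | CNC(Cc1cc(OC)c(OC)c(OC)c1OC)C(=O)Cc1ccc(OC)cc1.OC(=O)C(F)(F)F | intermediate
20 | 1-[4-(4-methoxyphenyl)-3-oxo-1-(2,3,4,5-tetramethoxyphenyl)butan-2-yl]-1-methylguanidine (not isolated) | CN(C(N)=N)C(Cc1cc(OC)c(OC)c(OC)c1OC)C(=O)Cc1ccc(OC)cc1 | intermediate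
21 | 4-(4-methoxybenzyl)-1-methyl-5-(2,3,4,5-tetramethoxybenzyl)-1H-imidazol-2-amine | Cn1c(N)nc(Cc2ccc(OC)cc2)c1Cc1cc(OC)c(OC)c(OC)c1OC | intermediate
22 | N-methylurea | CNC(N)=O | starting material
23 | 1-methylimidazolidine-2,4,5-trione (1-methylparabanic acid) | CN1C(=O)NC(=O)C1=O | intermediate
24 | 1-methyl-4-[(trimethylsilyl)oxy]-1H-imidazole-2,5-dione (not isolated) | CN1C(=O)N=C(O[Si](C)(C)C)C1=O | intermediate
25 | 4-{[4-(4-methoxybenzyl)-1-methyl-5-(2,3,4,5-tetramethoxybenzyl)-1H-imidazol-2-yl]amino}-1-methyl-1H-imidazole-2,5-dione | COc1ccc(Cc2nc(NC3=NC(=O)N(C)C3=O)n(C)c2Cc2cc(OC)c(OC)c(OC)c2OC)cc1 | intermediate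
26 | naamidine F, 4-{[5-[(4,5-dimethoxy-3,6-dioxocyclohexa-1,4-dien-1-yl)methyl]-4-(4-methoxybenzyl)-1-methyl-1H-imidazol-2-yl]amino}-1-methyl-1H-imidazole-2,5-dione | COC1=C(OC)C(=O)C(Cc2c(Cc3ccc(OC)cc3)nc(NC3=NC(=O)N(C)C3=O)n2C)=CC1=O | target

**Totals**
Total step count: 14. Longest linear sequence: 12 steps (steps 1–7, 9, 10, 11, 13, 14, from 2,3,4-trimethoxybenzaldehyde); steps 8 and 12 are one-step side branches.

**Three steps most likely to fail**

Step 6 (benzylation of the Boc-sarcosinate enolate). The risks are self-condensation of enolate 10, the lability of the electron-rich bromide 8 and bis-alkylation. The fallback sets out from aldehyde 6 and leaves out 7 and 8. Horner–Wadsworth–Emmons olefination of 6 with methyl 2-[(tert-butoxycarbonyl)amino]-2-(dimethoxyphosphoryl)acetate (DBU, CH2Cl2, rt) gives the Z-dehydroamino ester F1. Hydrogenation (H2, Pd/C, MeOH) gives the saturated Boc-amino ester F2. N-methylation of the carbamate (NaH, MeI, DMF, 0 °C) gives 11, where the fallback comes back to the route.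

Step 9 (crossed Claisen condensation). The risks are sluggish acylation of the stabilised aryl-acetate enolate by the hindered imidazolide and proton transfer instead of C–C bond formation. The fallback sets out from acid 12. Coupling with N,O-dimethylhydroxylamine hydrochloride (EDC·HCl, HOBt, iPr2NEt, CH2Cl2) gives the Weinreb amide F3. Addition of 4-methoxybenzylmagnesium chloride (THF, 0 °C) gives the Boc-protected amino ketone F4. TFA/CH2Cl2 then removes the Boc group and gives 19, where the fallback comes back to the route.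

Step 14 (CAN oxidation of 25). The risks are competing oxidation of the imidazole or the doubly benzylic CH2 groups and acid hydrolysis of the amidine-type dehydrohydantoin. The fallback sets out from 21 and moves the oxidation in front of the dehydrohydantoin. Compound 21 is protonated with TFA (1.1 equiv) and oxidised with CAN in MeCN/H2O at 0 °C; the guanidinium-like cation resists oxidation, and this gives the aminoimidazole quinone trifluoroacetate F5. Reduction with aqueous Na2S2O4 gives the hydroquinone salt F6. F6 is condensed with 24 (from 23 and excess BSA, which also frees the amine and silylates the phenols transiently; toluene, reflux; MeOH work-up) to give the hydroquinone F7. Mild oxidation of F7 (Ag2O, CH2Cl2, rt, or air) gives 26, where the fallback comes back to the route.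

**Further compounds**
F1 | step 6 | methyl (Z)-2-[(tert-butoxycarbonyl)amino]-3-(2,3,4,5-tetramethoxyphenyl)prop-2-enoate | COC(=O)/C(NC(=O)OC(C)(C)C)=C/c1cc(OC)c(OC)c(OC)c1OC
F2 | step 6 | methyl 2-[(tert-butoxycarbonyl)amino]-3-(2,3,4,5-tetramethoxyphenyl)propanoate (racemic) | COC(=O)C(Cc1cc(OC)c(OC)c(OC)c1OC)NC(=O)OC(C)(C)C
F3 | step 9 | tert-butyl {1-[methoxy(methyl)amino]-1-oxo-3-(2,3,4,5-tetramethoxyphenyl)propan-2-yl}(methyl)carbamate (racemic) | CON(C)C(=O)C(Cc1cc(OC)c(OC)c(OC)c1OC)N(C)C(=O)OC(C)(C)C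
F4 | step 9 | tert-butyl [4-(4-methoxyphenyl)-3-oxo-1-(2,3,4,5-tetramethoxyphenyl)butan-2-yl](methyl)carbamate (racemic) | CC(C)(C)OC(=O)N(C)C(Cc1cc(OC)c(OC)c(OC)c1OC)C(=O)Cc1ccc(OC)cc1
F5 | step 14 | 2-{[2-amino-4-(4-methoxybenzyl)-1-methyl-1H-imidazol-5-yl]methyl}-5,6-dimethoxy-1,4-benzoquinone trifluoroacetate | COC1=C(OC)C(=O)C(Cc2c(Cc3ccc(OC)cc3)nc(N)n2C)=CC1=O.OC(=O)C(F)(F)F
F6 | step 14 | 2-{[2-amino-4-(4-methoxybenzyl)-1-methyl-1H-imidazol-5-yl]methyl}-5,6-dimethoxybenzene-1,4-diol trifluoroacetate | Cn1c(N)nc(Cc2ccc(OC)cc2)c1Cc1cc(O)c(OC)c(OC)c1O.OC(=O)C(F)(F)F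
F7 | step 14 | 4-{[5-(2,5-dihydroxy-3,4-dimethoxybenzyl)-4-(4-methoxybenzyl)-1-methyl-1H-imidazol-2-yl]amino}-1-methyl-1H-imidazole-2,5-dione | COc1ccc(Cc2nc(NC3=NC(=O)N(C)C3=O)n(C)c2Cc2cc(O)c(OC)c(OC)c2O)cc1
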